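The target was where I began: I asked first what the flask must hold at its end, and then how fast it gets there.

| flask | substrate | coupling partner | remark | time |
|---|---|---|---|---|
| violet | 1.1 M | 0.92 M | run made earlier |  |
| teal | 1.1 M | 1.5 M | run made earlier |  |
| amber | 0.55 M | 0.66 M | run made earlier |  |
| flask | 1.1 M | 0.660 M |  | 2.5 min |

| run | time / min | target / % | intermediate A / % | substrate / % |
|---|---|---|---|---|
| violet | 0.200 | 73.9 | 11.5 | 14.1 |
| violet | 0.333 | 77.8 | 14.6 | 8.1 |
| violet | 0.500 | 78.8 | 16.1 | 4.1 |
| violet | 0.667 | 79.5 | 16.7 | 2.8 |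
| violet | 1.00 | 79.8 | 18.2 | 1.1 |
| violet | 1.50 | 80.7 | 18.4 | 0.4 |
| violet | 2.50 | 80.7 | 17.4 | 0.2 |
| teal | 0.333 | 93.4 | 6.1 | 0.3 |
| teal | 0.667 | 93.3 | 4.3 | 0 |
| teal | 1.00 | 93.6 | 3.4 | 0 |
| teal | 1.33 | 93.9 | 3.1 | 0 |
| teal | 2.00 | 93.1 | 2.2 | 0 |
| teal | 2.50 | 93.5 | 1.8 | 0.1 |
| amber | 0.200 | 78.4 | 11.2 | 9.6 |
| amber | 0.417 | 84.5 | 12.8 | 1.6 |
| amber | 0.667 | 86.0 | 12.6 | 0.3 |
| amber | 1.33 | 85.7 | 10.9 | 0.1 |
| amber | 2.50 | 85.8 | 8.3 | 0.1 |

(scatter of a reading: 0.3 percentage points)



1. concentration of target at 2.5 min, in M
2. concentration of intermediate A at 2.5 min, in M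

In the violet run, charged with less coupling partner than substrate, target and intermediate A together held 99.1% of the substrate at 1.50 min. I then turned the question round and asked what intermediate A's disappearance takes. It faded in the teal run, from 6.1% to 1.8%, and there coupling partner was charged above substrate. The flask stood at 0.600 equivalents against 1.36 in the teal run, with coupling partner as the limiting reagent. So I reckoned:

[target] ≈ 0.660 M

[intermediate A] ≈ 1.1 M − 0.660 M = 0.440 M

This surplus, substrate charged minus coupling partner charged, was 0.180 M in the violet run, where intermediate A read 0.202 M at 1.50 min.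

For the speed, late violet substrate fell from 2.8% to 0.4%, a half-life read as about 0.297 min. The asked 2.5 min is 8.42 such half-lives, so I expected the end state to stand by then.

The forecast gave 0.65 M of target, a little below my figure, and 0.435 M of intermediate A, with coupling partner “consumed within about 0.5 min”.

The flask gave 0.656 M of target and 0.437 M of intermediate A, against the surplus of 0.440 M.

    substrate → intermediate A (k = 0.0308 s⁻¹)
    substrate + coupling partner → target (k = 0.500 M⁻¹ s⁻¹)
    coupling partner + intermediate A → intermediate B (k = 0.0194 M⁻¹ s⁻¹)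
    intermediate B → side product (k = 0.0258 s⁻¹)

In the flask, substrate went to target 11 times as fast as to intermediate A at the start, but 0.0029 times as fast at 2.50 min. One neighbour flask was charged with 0.17 M of coupling partner. There the surplus gives 0.930 M as the expected intermediate A, and the computed result is 0.921 M of intermediate A with 0.170 M of target.

The data were computed with made-up constants; noise was put on by code.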